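**Strategy.** The route rests on disconnecting ring A of the flavanone unit from its C2–C3–C4 chain at O1–C8a and C4–C4a. In the key step the sodium alkoxide of an (S)-β-hydroxy nitrile, already carrying the 8-arylflavone and the C2 stereocentre, adds to 3,5-dimethoxybenzyne; the aryl anion then closes ring C onto the nitrile carbon (C4), and acidic work-up unveils the ketone. The step exploits the 1,3,5-oxygenation of ring A: the methoxy group at C5, next to C4a, steers the alkoxide to C8a and places the carbanion at C4a. The precursor comes from a Suzuki coupling of 8-iodo-5,7,4'-trimethoxyflavone; BCl3 finally frees the two chelated 5-hydroxyls and the 4'-phenol.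

Key step: step 9

Remark: the biaryl axis between C8'' of the flavone and C3' of the flavanone B ring has no configuration in the target and is treated as freely rotating; compounds 1, 3 and 8 are taken as catalogue compounds.

**Step 1**
Reactants: 1 5,7-dimethoxy-2-(4-methoxyphenyl)-4H-chromen-4-one (apigenin trimethyl ether)
Product: 2 8-iodo-5,7-dimethoxy-2-(4-methoxyphenyl)-4H-chromen-4-one
Conditions: I2 (1.2 equiv), CF3CO2Ag (1.2 equiv), CH2Cl2, 0 °C to rt, dark
Reagents that add atoms: iodine, [I][I]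
Why: Silver-assisted electrophilic aromatic iodination; with the 5-oxygen methylated, a 5,7-dialkoxyflavone should react at C8, between the 7-methoxy group and the ring oxygen, in preference to C6 or the anisyl ring.

**Step 2**
Reactants: 3 methyl 4-(benzyloxy)-3-bromobenzoate
Product: 4 3-[4-(benzyloxy)-3-bromophenyl]-3-oxopropanenitrile
Conditions: MeCN (2.3 equiv), n-BuLi (2.2 equiv), THF, −78 °C; then 3, −78 to −40 °C; 1 M HCl quench
Reagents that add atoms: acetonitrile, CC#N
Why: Claisen-type acylation of lithioacetonitrile by the methyl ester; the β-keto nitrile is deprotonated as it forms, which should stop a second addition, and the aryl bromide is inert to the stabilised carbanion at −78 °C.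

**Step 3**
Reactants: 4 3-[4-(benzyloxy)-3-bromophenyl]-3-oxopropanenitrile
Product: 5 (3S)-3-[4-(benzyloxy)-3-bromophenyl]-3-hydroxypropanenitrile
Conditions: RuCl[(S,S)-TsDPEN](p-cymene) (1 mol %), HCO2H–Et3N (5:2), DMF, 30 °C
Reagents that add atoms: none
Why: Noyori–Ikariya asymmetric transfer hydrogenation of an aryl ketone; the (S,S)-TsDPEN ruthenium hydride should deliver hydride to the face that gives the (S)-benzylic alcohol (the sense of acetophenone to (S)-1-phenylethanol, with CH2CN in place of methyl), leaving the bromide, benzyl ether and nitrile untouched.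

**Step 4**
Reactants: 5 (3S)-3-[4-(benzyloxy)-3-bromophenyl]-3-hydroxypropanenitrile
Product: 6 (3S)-3-[4-(benzyloxy)-3-(4,4,5,5-tetramethyl-1,3,2-dioxaborolan-2-yl)phenyl]-3-hydroxypropanenitrile
Conditions: bis(pinacolato)diboron (1.2 equiv), PdCl2(dppf) (3 mol %), KOAc (3 equiv), 1,4-dioxane, 85 °C
Reagents that add atoms: bis(pinacolato)diboron, CC1(C)OB(OC1(C)C)B1OC(C)(C)C(C)(C)O1
Why: Miyaura borylation of the aryl bromide; KOAc is too weak a base to dehydrate the β-hydroxy nitrile and the carbinol centre is not involved.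

**Step 5**
Reactants: 2 8-iodo-5,7-dimethoxy-2-(4-methoxyphenyl)-4H-chromen-4-one; 6 (3S)-3-[4-(benzyloxy)-3-(4,4,5,5-tetramethyl-1,3,2-dioxaborolan-2-yl)phenyl]-3-hydroxypropanenitrile
Product: 7 (3S)-3-{4-(benzyloxy)-3-[5,7-dimethoxy-2-(4-methoxyphenyl)-4-oxo-4H-chromen-8-yl]phenyl}-3-hydroxypropanenitrile
Conditions: Pd(OAc)2 (5 mol %), SPhos (10 mol %), K3PO4 (3 equiv), toluene–H2O (10:1), 80 °C
Reagents that add atoms: none
Why: Suzuki–Miyaura cross-coupling; the electron-rich biaryl phosphine is chosen for the tri-ortho-substituted axis, and mild K3PO4 should spare the β-hydroxy nitrile and the flavone.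

**Step 6**
Reactants: 8 3,5-dimethoxyphenol
Product: 9 3,5-dimethoxyphenyl N-isopropylcarbamate
Conditions: i-PrNCO (1.5 equiv), Et3N (0.2 equiv), CH2Cl2, rt
Reagents that add atoms: isopropyl isocyanate, CC(C)N=C=O
Why: Base-catalysed addition of the phenol to the isocyanate gives a carbamate that directs metalation and can later be removed under mild conditions.

**Step 7**
Reactants: 9 3,5-dimethoxyphenyl N-isopropylcarbamate
Product: 13 3,5-dimethoxy-2-(trimethylsilyl)phenyl N-isopropylcarbamate, via N-silylated carbamate 10 (not isolated), via ortho-lithiated carbamate 11 (not isolated), via bis-silylated carbamate 12 (not isolated)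
Conditions: TBSOTf (1.1 equiv), TMEDA (1.1 equiv), Et2O, 0 °C to rt; then TMEDA (2 equiv), n-BuLi (2 equiv), −78 °C; then TMSCl (4 equiv), −78 °C to rt; aq. NaHSO4
Reagents that add atoms: chlorotrimethylsilane, C[Si](C)(C)Cl
Why: Snieckus directed ortho-metalation; after transient N-silylation the O-carbamate and the 3-methoxy group should direct lithiation cooperatively to C2, the carbon between them, TMSCl quenches the aryllithium, and the N-silyl group is lost on aqueous work-up.

**Step 8**
Reactants: 13 3,5-dimethoxy-2-(trimethylsilyl)phenyl N-isopropylcarbamate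
Product: 15 3,5-dimethoxy-2-(trimethylsilyl)phenyl trifluoromethanesulfonate, via 3,5-dimethoxy-2-(trimethylsilyl)phenol 14 (not isolated)
Conditions: Et2NH (1.3 equiv), DBU (1.5 equiv), MeCN, 40 °C; then PhNTf2 (1.5 equiv), rt
Reagents that add atoms: N-phenylbis(trifluoromethanesulfonimide), O=S(=O)(N(c1ccccc1)S(=O)(=O)C(F)(F)F)C(F)(F)F
Why: Base-induced E1cB cleavage of the secondary carbamate (the isocyanate is trapped by Et2NH as a urea) frees the phenoxide, which PhNTf2 sulfonylates to give the ortho-silylaryl triflate aryne precursor.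

**Step 9**
Reactants: 7 (3S)-3-{4-(benzyloxy)-3-[5,7-dimethoxy-2-(4-methoxyphenyl)-4-oxo-4H-chromen-8-yl]phenyl}-3-hydroxypropanenitrile; 15 3,5-dimethoxy-2-(trimethylsilyl)phenyl trifluoromethanesulfonate
Product: 20 (2S)-2-{4-(benzyloxy)-3-[5,7-dimethoxy-2-(4-methoxyphenyl)-4-oxo-4H-chromen-8-yl]phenyl}-5,7-dimethoxy-2,3-dihydro-4H-chromen-4-one, via sodium alkoxide 16 (not isolated), via 3,5-dimethoxybenzyne 17 (not isolated), via aryl carbanion 18 (not isolated), via cyclic N-sodio ketimine 19 (not isolated)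
Conditions: NaH (1.05 equiv), THF, 0 °C; then 15 (1.3 equiv), KF (3 equiv), 18-crown-6 (3 equiv), THF, 0 °C to rt; then 1 M aq. HCl–THF, 0 °C to rt
Reagents that add atoms: water, O
Why: Proposed new method: fluoride liberates 3,5-dimethoxybenzyne 17 from 15, the alkoxide oxygen of 16 adds to the aryne carbon remote from the flanking methoxy group (future C8a), and the aryl carbanion 18 thus generated next to that methoxy group (future C4a) adds to the tethered nitrile carbon (future C4) to give the cyclic N-sodio ketimine 19, which aqueous acid hydrolyses to the ketone; an aliphatic β-hydroxy nitrile has not been used in this way, but the alkoxide carries no proton to quench 18 and a nitrile is a competent trap for aryl anions. The closest known reaction types are the fluoride-induced annulation of arynes with methyl salicylates to give xanthones, the aryne insertion into the N–C(O) bond of β-lactams to give 2,3-dihydroquinolin-4-ones, and the Parham cyclisation of aryllithiums onto tethered nitriles. Ring C is the only ring closed, by 6-exo-dig attack of the aryl carbanion on the nitrile after the intermolecular O–aryl bond formation. No stereocentre is created: C2 keeps the S configuration set in step 3 because its C–O bond is never broken. The step needs regioselectivity at the aryne, which the methoxy group next to the triple bond should secure through the usual distal attack on 3-alkoxyarynes, and it needs the ketone to stay masked while base is present, which the nitrile should secure because no alkoxide leaving group is released and the ketimide cannot undergo E1cB opening of ring C before the acidic quench.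

**Step 10**
Reactants: 20 (2S)-2-{4-(benzyloxy)-3-[5,7-dimethoxy-2-(4-methoxyphenyl)-4-oxo-4H-chromen-8-yl]phenyl}-5,7-dimethoxy-2,3-dihydro-4H-chromen-4-one
Product: 21 (2S)-5-hydroxy-2-{4-hydroxy-3-[5-hydroxy-7-methoxy-2-(4-methoxyphenyl)-4-oxo-4H-chromen-8-yl]phenyl}-7-methoxy-2,3-dihydro-4H-chromen-4-one
Conditions: BCl3 (8 equiv, 1 M in CH2Cl2), pentamethylbenzene (3 equiv), CH2Cl2, −78 to 0 °C; then MeOH, aqueous work-up
Reagents that add atoms: none
Why: Chelation-controlled Lewis-acid ether cleavage; BCl3 bound to each C4 carbonyl should cleave only the peri methyl ether (C5 of the flavanone, C5'' of the flavone) through a six-membered boron chelate, the benzyl ether falls at −78 °C with pentamethylbenzene as cation scavenger, and the non-chelated 7-, 7''- and 4'''-methyl ethers and the C2 stereocentre should be left alone at 0 °C or below.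

**Compound list**

1 | 5,7-dimethoxy-2-(4-methoxyphenyl)-4H-chromen-4-one | COc1ccc(-c2cc(=O)c3c(OC)cc(OC)cc3o2)cc1 | starting material
2 | 8-iodo-5,7-dimethoxy-2-(4-methoxyphenyl)-4H-chromen-4-one | COc1ccc(-c2cc(=O)c3c(OC)cc(OC)c(I)c3o2)cc1 | intermediate
3 | methyl 4-(benzyloxy)-3-bromobenzoate | COC(=O)c1ccc(OCc2ccccc2)c(Br)c1 | starting material
4 | 3-[4-(benzyloxy)-3-bromophenyl]-3-oxopropanenitrile | N#CCC(=O)c1ccc(OCc2ccccc2)c(Br)c1 | intermediate
5 | (3S)-3-[4-(benzyloxy)-3-bromophenyl]-3-hydroxypropanenitrile | N#CC[C@H](O)c1ccc(OCc2ccccc2)c(Br)c1 | intermediate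
6 | (3S)-3-[4-(benzyloxy)-3-(4,4,5,5-tetramethyl-1,3,2-dioxaborolan-2-yl)phenyl]-3-hydroxypropanenitrile | N#CC[C@H](O)c1ccc(OCc2ccccc2)c(B3OC(C)(C)C(C)(C)O3)c1 | intermediate
7 | (3S)-3-{4-(benzyloxy)-3-[5,7-dimethoxy-2-(4-methoxyphenyl)-4-oxo-4H-chromen-8-yl]phenyl}-3-hydroxypropanenitrile | COc1ccc(-c2cc(=O)c3c(OC)cc(OC)c(-c4cc([C@@H](O)CC#N)ccc4OCc5ccccc5)c3o2)cc1 | intermediate
8 | 3,5-dimethoxyphenol | COc1cc(O)cc(OC)c1 | starting material
9 | 3,5-dimethoxyphenyl N-isopropylcarbamate | COc1cc(OC)cc(OC(=O)NC(C)C)c1 | intermediate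
10 | 3,5-dimethoxyphenyl N-(tert-butyldimethylsilyl)-N-isopropylcarbamate | COc1cc(OC)cc(OC(=O)N(C(C)C)[Si](C)(C)C(C)(C)C)c1 | intermediate (not isolated)
11 | 2-lithio-3,5-dimethoxyphenyl N-(tert-butyldimethylsilyl)-N-isopropylcarbamate | COc1cc(OC)c([Li])c(OC(=O)N(C(C)C)[Si](C)(C)C(C)(C)C)c1 | intermediate (not isolated)
12 | 3,5-dimethoxy-2-(trimethylsilyl)phenyl N-(tert-butyldimethylsilyl)-N-isopropylcarbamate | COc1cc(OC)c([Si](C)(C)C)c(OC(=O)N(C(C)C)[Si](C)(C)C(C)(C)C)c1 | intermediate (not isolated)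
13 | 3,5-dimethoxy-2-(trimethylsilyl)phenyl N-isopropylcarbamate | COc1cc(OC)c([Si](C)(C)C)c(OC(=O)NC(C)C)c1 | intermediate
14 | 3,5-dimethoxy-2-(trimethylsilyl)phenol | COc1cc(OC)c([Si](C)(C)C)c(O)c1 | intermediate (not isolated)
15 | 3,5-dimethoxy-2-(trimethylsilyl)phenyl trifluoromethanesulfonate | COc1cc(OC)c([Si](C)(C)C)c(OS(=O)(=O)C(F)(F)F)c1 | intermediate
16 | sodium (1S)-1-{4-(benzyloxy)-3-[5,7-dimethoxy-2-(4-methoxyphenyl)-4-oxo-4H-chromen-8-yl]phenyl}-2-cyanoethoxide | [Na+].COc1ccc(-c2cc(=O)c3c(OC)cc(OC)c(-c4cc([C@@H]([O-])CC#N)ccc4OCc5ccccc5)c3o2)cc1 | intermediate (not isolated)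
17 | 3,5-dimethoxybenzyne (1,2-didehydro-3,5-dimethoxybenzene) | COC1=CC(OC)=CC#C1 | intermediate (not isolated)
18 | sodium 2-[(1S)-1-aryl-2-cyanoethoxy]-4,6-dimethoxyphenide (aryl = the 4-benzyloxy-3-flavonylphenyl group of 7) | [Na+].COc1ccc(-c2cc(=O)c3c(OC)cc(OC)c(-c4cc([C@@H](Oc5cc(OC)cc(OC)[c-]5)CC#N)ccc4OCc6ccccc6)c3o2)cc1 | intermediate (not isolated)
19 | N-sodio (2S)-4-imino-5,7-dimethoxychromane bearing the 4-benzyloxy-3-flavonylphenyl group at C2 | [Na+].COc1ccc(-c2cc(=O)c3c(OC)cc(OC)c(-c4cc([C@@H]5CC(=[N-])c6c(OC)cc(OC)cc6O5)ccc4OCc7ccccc7)c3o2)cc1 | intermediate (not isolated)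
20 | (2S)-2-{4-(benzyloxy)-3-[5,7-dimethoxy-2-(4-methoxyphenyl)-4-oxo-4H-chromen-8-yl]phenyl}-5,7-dimethoxy-2,3-dihydro-4H-chromen-4-one | COc1ccc(-c2cc(=O)c3c(OC)cc(OC)c(-c4cc([C@@H]5CC(=O)c6c(OC)cc(OC)cc6O5)ccc4OCc7ccccc7)c3o2)cc1 | intermediate
21 | (2S)-5-hydroxy-2-{4-hydroxy-3-[5-hydroxy-7-methoxy-2-(4-methoxyphenyl)-4-oxo-4H-chromen-8-yl]phenyl}-7-methoxy-2,3-dihydro-4H-chromen-4-one | COc1ccc(-c2cc(=O)c3c(O)cc(OC)c(-c4cc([C@@H]5CC(=O)c6c(O)cc(OC)cc6O5)ccc4O)c3o2)cc1 | target

**Step count.** Total: 10 steps. Longest linear sequence: 6 steps (steps 2, 3, 4, 5, 9, 10, from compound 3).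

**Steps most likely to fail**

1. Step 9 (proposed new method). The aryl carbanion may be protonated, or may take a proton from the carbon next to the nitrile and trigger β-elimination, before it reaches the nitrile carbon; the ketimide may also be N-arylated by surplus aryne. Fallback with known chemistry, setting out from 7: treat 7 with 15 and CsF in MeCN at rt, where the alcohol adds to the aryne with the same regiochemistry and the medium protonates the aryl anion (O-arylation of an alcohol by an aryne). This should give the aryl ether (3S)-3-{4-(benzyloxy)-3-[5,7-dimethoxy-2-(4-methoxyphenyl)-4-oxo-4H-chromen-8-yl]phenyl}-3-(3,5-dimethoxyphenoxy)propanenitrile F1. Ring C is then closed by an intramolecular Houben–Hoesch acylation of the phloroglucinol-type ring (ZnCl2, HCl, Et2O, 0 °C, then aqueous hydrolysis of the ketiminium salt), which comes back to the route at 20.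

2. Step 10. The boron Lewis acid may open ring C by retro-oxa-Michael reaction or ionise the benzylic C2–O1 bond, with loss of configuration, and may attack the non-chelated methyl ethers on warming. Fallback, setting out from 20: hydrogenolysis of the benzyl ether (H2, 10% Pd/C, EtOAc, rt) to the phenol (2S)-2-{4-hydroxy-3-[5,7-dimethoxy-2-(4-methoxyphenyl)-4-oxo-4H-chromen-8-yl]phenyl}-5,7-dimethoxy-2,3-dihydro-4H-chromen-4-one F2. The two peri methyl ethers are then cleaved by chelation-directed iodide demethylation with MgI2·OEt2 in THF at 40 °C, which arrives at 21.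

3. Step 5. Transmetalation at the hindered axis may be slow, so that protodeboronation of 6 and base-induced loss of water from the β-hydroxy nitrile compete during prolonged heating. Fallback, setting out from 3, which couples at the robust ester stage:
   - Miyaura borylation of 3 (conditions of step 4) to methyl 4-(benzyloxy)-3-(4,4,5,5-tetramethyl-1,3,2-dioxaborolan-2-yl)benzoate F3.
   - Suzuki coupling of F3 with 2 to methyl 4-(benzyloxy)-3-[5,7-dimethoxy-2-(4-methoxyphenyl)-4-oxo-4H-chromen-8-yl]benzoate F4.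
   - Acylation of lithioacetonitrile (inverse addition, THF, −78 °C) to 3-{4-(benzyloxy)-3-[5,7-dimethoxy-2-(4-methoxyphenyl)-4-oxo-4H-chromen-8-yl]phenyl}-3-oxopropanenitrile F5.
   - Transfer hydrogenation with the catalyst of step 3, which rejoins the route at 7.

**Further compounds**

F1 | step 9 | (3S)-3-{4-(benzyloxy)-3-[5,7-dimethoxy-2-(4-methoxyphenyl)-4-oxo-4H-chromen-8-yl]phenyl}-3-(3,5-dimethoxyphenoxy)propanenitrile | COc1ccc(-c2cc(=O)c3c(OC)cc(OC)c(-c4cc([C@@H](Oc5cc(OC)cc(OC)c5)CC#N)ccc4OCc6ccccc6)c3o2)cc1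
F2 | step 10 | (2S)-2-{4-hydroxy-3-[5,7-dimethoxy-2-(4-methoxyphenyl)-4-oxo-4H-chromen-8-yl]phenyl}-5,7-dimethoxy-2,3-dihydro-4H-chromen-4-one | COc1ccc(-c2cc(=O)c3c(OC)cc(OC)c(-c4cc([C@@H]5CC(=O)c6c(OC)cc(OC)cc6O5)ccc4O)c3o2)cc1
F3 | step 5 | methyl 4-(benzyloxy)-3-(4,4,5,5-tetramethyl-1,3,2-dioxaborolan-2-yl)benzoate | COC(=O)c1ccc(OCc2ccccc2)c(B3OC(C)(C)C(C)(C)O3)c1
F4 | step 5 | methyl 4-(benzyloxy)-3-[5,7-dimethoxy-2-(4-methoxyphenyl)-4-oxo-4H-chromen-8-yl]benzoate | COc1ccc(-c2cc(=O)c3c(OC)cc(OC)c(-c4cc(C(=O)OC)ccc4OCc5ccccc5)c3o2)cc1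
F5 | step 5 | 3-{4-(benzyloxy)-3-[5,7-dimethoxy-2-(4-methoxyphenyl)-4-oxo-4H-chromen-8-yl]phenyl}-3-oxopropanenitrile | COc1ccc(-c2cc(=O)c3c(OC)cc(OC)c(-c4cc(C(=O)CC#N)ccc4OCc5ccccc5)c3o2)cc1
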